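Readings and results stem from a simulated flask on assumed constants, noise included.

**The dose.** The first rung, at early times, was the dose. At the end of the feed, 0.833 min, the alder run held 6.2% target and the birch run 10.3%.

all flasks: starting material 1.6 M (fed, over 50 s)

| flask | coupling partner | second substrate | remark | time |
|---|---|---|---|---|
| alder | 0.50 equiv | 0.20 equiv | run made earlier; the fed solution adds 0.10 times the starting volume |  |
| birch | 0.75 equiv | 0.20 equiv | run made earlier; the fed solution adds 0.10 times the starting volume |  |
| flask | 1.00 equiv | 0.200 equiv | the fed solution adds 0.10 times the starting volume | 12 min |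

| run | time / min | target / % | starting material / % |
|---|---|---|---|
| alder | 0.833 | 6.2 | 89.7 |
| alder | 2.00 | 14.0 | 80.0 |
| alder | 5.00 | 14.1 | 78.9 |
| alder | 12.0 | 12.9 | 80.7 |
| birch | 0.833 | 10.3 | 85.8 |
| birch | 2.00 | 18.1 | 73.3 |
| birch | 5.00 | 17.9 | 72.6 |
| birch | 12.0 | 15.5 | 76.6 |

(readings scatter by 0.5 percentage points)

- charges are per starting volume, the dose included; the dosed solution carries all of it

- the moment within 12 min at which there is most target
- the amount of target, in percent of the starting material charged, at that time

**The plateau.** The next rung came after the feed. Target in alder read 14.0% at 2.00 min and 14.1% at 5.00 min, and in birch 18.1% and 17.9%: flat within the scatter. So I placed the peak of the flask inside that interval.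

**The fade.** The last rung was a decline. By 12.0 min, alder had dropped to 12.9% and birch to 15.5%.

**Counting turnovers.** In both runs the coupling partner was charged below one equivalent of starting material, which made it the limiting reagent by charge. So I counted one partner per target and took the partner share: plateau target divided by equivalents of partner charged. It read 28.1% in alder and 24.0% in birch. Taken as a power of the charge, this share fell with exponent 0.389. For the flask that gave me a share of 21.5%, so 21.5% target.

**The forecast.** It said 21.3% at 2.8 min, slightly below my figure, reading the peak as “roughly order 0.6 in coupling partner”.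

**The flask.** It gave 22.4% at 3.02 min, and the forecast held.

    2 coupling partner → homo dimer (k = 0.00336 L mol⁻¹ s⁻¹)
    target ⇌ isomer of the product (K = 0.480, k = 0.196 s⁻¹)
    starting material + coupling partner ⇌ target (K = 1.00 L mol⁻¹, k = 0.0109 L mol⁻¹ s⁻¹)
    second substrate + coupling partner ⇌ second product (K = 1.86 L mol⁻¹, k = 0.0653 L mol⁻¹ s⁻¹)

**The neighbour.** The flask's partner share came to 22.4%, above my 21.5%. The neighbouring flask held 0.250 equiv of coupling partner, with the other charges and the time as in the flask. The same reckoning gave it a share of 36.8%, so 9.20% target. It reached 8.35%, a share of 33.4%, which is lower than reckoned. At 12 min it held 7.82% target, with 24% of its partner still free.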